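If electrophile and nucleophile are consumed one for one, begin with the nucleophile, whose concentration should set the order of the rate.

common to all: electrophile 0.21 M
- Tuesday's: nucleophile 2 equiv; free base 0.40 equiv; run made earlier
- Sunday's: nucleophile 2 equiv; free base 1.6 equiv; run made earlier
- flask: nucleophile 2.00 equiv; free base 0.800 equiv; time 1.5 h

| run | time / min | electrophile / % | target / % |
|---|---|---|---|
| Tuesday's | 4.00 | 98.1 | 1.5 |
| Tuesday's | 8.00 | 96.2 | 3.9 |
| Tuesday's | 15.0 | 93.1 | 6.7 |
| Tuesday's | 30.0 | 86.5 | 12.1 |
| Tuesday's | 50.0 | 79.4 | 18.0 |
| Sunday's | 5.00 | 97.6 | 2.3 |
| Sunday's | 15.0 | 92.7 | 6.8 |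
| Sunday's | 25.0 | 88.7 | 11.3 |
| Sunday's | 40.0 | 83.1 | 15.9 |
| Sunday's | 50.0 | 79.8 | 18.4 |

(standard deviation of a reading: 0.3 percentage points)

* part of the electrophile that has reacted at 1.5 h
* share of free nucleophile in free nucleophile and protonated nucleophile together, at 1.5 h

- the earlier runs do not show how much of nucleophile is bound; that part of a forecast is a guess

First ask whether free base enters the rate. Sunday's run carried 4.00 times the free base of Tuesday's, yet the electrophile left at the last reading differs by 0.4 percentage points, against a scatter of 0.3 points. So leave free base out.

Next ask what the nucleophile does. Both runs hold it at the same charge, so comparing them does not show its order; assume first order in electrophile and in nucleophile. Let a and b be the electrophile and nucleophile left, each as a share of its own charge, e the equivalents of nucleophile, C the starting electrophile concentration and t the time. Then ln(b/a) = k·C·(e − 1)·t. From Tuesday's last reading, take k, the second-order rate constant, as 0.697 /M/h.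

Now put in this flask's charge and time: my reckoning gives 32.9% reacted. The free share stays a guess, since neither run shows bound nucleophile.

The forecast gives 32.3% reacted, a little less than mine, and 99% free, reasoning “so little nucleophile should be protonated”.

The flask gives 31.8% reacted and 83.6% free.

    acid set free + free base ⇌ salt of the base (K = 18.0 /M, k = 76.0 /M/h)
    nucleophile + acid set free ⇌ idle adduct, settled at all times (K = 4.20 /M)
    electrophile + nucleophile → acid set free + target (k = 0.740 /M/h)
    nucleophile + acid set free ⇌ protonated nucleophile, settled at all times (K = 84.0 /M)
    nucleophile + target → over-reaction product (k = 0.680 /M/h)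

Set the reckoned 32.9% beside the flask's 31.8%. The forecast and the flask part on the free share: at 1.50 h the flask holds 0.0558 M of protonated nucleophile, and 97% of its free base is still unbound. Now raise the nucleophile to 8.00 equiv, hold the other charges and the time, and keep the same k: the reckoning gives 80.7% reacted, and that neighbouring flask gives 79.4%, with 34.7% as target and 44.7% as over-reaction product.

(All runs come from a simulation on assumed constants, noise included.)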